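**Strategy.** Ring numbering: O1, O2, C3 (CH bearing the acetic acid arm), C4, C5, C6 (methoxy ketal carbon bearing the chain). Everything rests on reading the C3–C4–C5–C6 arc as a cyclobutanone in disguise: C4 and C5 are one molecule of ethylene, C3 and C6 the α-carbon and central carbon of a keteniminium ion. A single [2+2] cycloaddition therefore joins ethylene to both ring carbons at once. Its precursor is simply the dimethylamide of monomethyl succinate. After the alkynyl chain is added to the cyclobutanone, strain-driven β-scission of the C3–C6 bond under O2 inserts the peroxide, methanol closes the ketal, a covalent resolution fixes absolute configuration, and a late Sonogashira coupling completes the enyne.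

Key step: step 2

Remark: the ring expansion of step 4 passes C3 through a planar radical, so C3 necessarily arises racemic. The single enantiomer is therefore secured by separating diastereomeric oxazolidinone imides in step 7. Racemic compounds are drawn as one enantiomer, with starred (relative) descriptors.

**Step 1**
Reactants: 1 methyl 4-chloro-4-oxobutanoate; 2 dimethylamine
Product: 3 methyl 4-(dimethylamino)-4-oxobutanoate
Conditions: Me2NH (2 M in THF), Et3N, CH2Cl2, 0 °C to rt
Reagents that add atoms: none
Why: Schotten–Baumann-type N-acylation, in which the acid chloride is far more electrophilic than the methyl ester, so only the tertiary amide should form.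

**Step 2**
Reactants: 3 methyl 4-(dimethylamino)-4-oxobutanoate; 4 ethylene
Product: 7 methyl 2-(2-oxocyclobutyl)acetate (racemic), via keteniminium triflate 5 (not isolated), via cyclobutaniminium triflate 6 (not isolated)
Conditions: Tf2O (1.2 equiv), 2,4,6-collidine (1.2 equiv), ClCH2CH2Cl, ethylene (10 bar), 0 to 80 °C; then H2O, rt
Reagents that add atoms: water, O
Why: Tf2O O-sulfonylates the amide and collidine removes the α-proton to give keteniminium ion 5, whose central carbon and α-carbon add across ethylene in a thermal, asynchronous [2+2] cycloaddition; water then hydrolyses iminium salt 6 to the ketone. This is the Ghosez keteniminium–olefin cycloaddition, a known route to cyclobutanones that is also used with ethylene and with keteniminium ions carrying a single α-substituent. The four-membered ring is closed by intermolecular [2+2] cycloaddition, its two new C–C bonds (C5–C6 at the iminium carbon, C3–C4 at the α-carbon) arising in the same event. The one new stereocentre, the ring carbon bearing the ester arm, forms racemic and is deliberately left uncontrolled because step 4 erases it. Regiochemistry is moot for symmetrical ethylene; the step needs chemoselective activation of the amide over the ester (the amide oxygen is much the stronger nucleophile toward Tf2O) and capture by ethylene ahead of self-condensation or attack by the ester carbonyl, which a hindered base, high ethylene pressure and dilution should secure.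

**Step 3**
Reactants: 7 methyl 2-(2-oxocyclobutyl)acetate; 8 (5-chloropent-1-yn-1-yl)trimethylsilane
Product: 10 methyl 2-{2-hydroxy-2-[5-(trimethylsilyl)pent-4-yn-1-yl]cyclobutyl}acetate (racemic; hydroxyl cis to the ester arm), via Grignard reagent 9 (not isolated)
Conditions: 8, Mg, I2 (cat.), THF, reflux; CeCl3, THF, −78 °C; then 7, −78 °C; sat. aq. NH4Cl added at −78 °C; crude product used at once
Reagents that add atoms: none
Why: Imamoto-type 1,2-addition of the organocerium reagent made from 9 and CeCl3, which should add to the strained ketone far faster than to the methyl ester and without enolisation, attack anti to the ester arm placing the hydroxyl cis to it and the cold quench keeping the alkoxide from lactonising; both stereocentres are erased in step 4, so their control is immaterial.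

**Step 4**
Reactants: 10 methyl 2-{2-hydroxy-2-[5-(trimethylsilyl)pent-4-yn-1-yl]cyclobutyl}acetate
Product: 12 methyl 2-{6-hydroxy-6-[5-(trimethylsilyl)pent-4-yn-1-yl]-1,2-dioxan-3-yl}acetate (racemic; both hemiketal epimers), via open-chain hydroperoxy ketone 11 (not isolated)
Conditions: Co(acac)2 (0.2–1 equiv), O2 (1 atm), CH2Cl2, rt to 40 °C
Reagents that add atoms: dioxygen, O=O
Why: Cobalt-mediated aerobic oxidative ring expansion of a cyclobutanol, in which homolysis of the cobalt alkoxide gives the tertiary alkoxy radical, strain-driven β-scission on the more substituted side gives a secondary radical at C3 that traps O2, and hydroperoxide 11 closes onto the new ketone as the six-membered peroxyhemiketal; C3 arises racemic and C6 is an equilibrating hemiketal centre.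

**Step 5**
Reactants: 12 methyl 2-{6-hydroxy-6-[5-(trimethylsilyl)pent-4-yn-1-yl]-1,2-dioxan-3-yl}acetate
Product: 13 methyl 2-{(3S*,6R*)-6-methoxy-6-[5-(trimethylsilyl)pent-4-yn-1-yl]-1,2-dioxan-3-yl}acetate (racemic)
Conditions: MeOH, TsOH·H2O (cat.), 4 Å MS, rt
Reagents that add atoms: methanol, CO
Why: Acid-catalysed peroxyketalisation through the ring peroxycarbenium ion under thermodynamic control, where the anomeric effect should place OMe axial and both carbon substituents equatorial, fixing C6 relative to C3 (OMe cis to the ester arm); the methyl ester cannot scramble in methanol.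

**Step 6**
Reactants: 13 methyl 2-{(3S*,6R*)-6-methoxy-6-[5-(trimethylsilyl)pent-4-yn-1-yl]-1,2-dioxan-3-yl}acetate
Product: 14 2-[(3S*,6R*)-6-methoxy-6-(pent-4-yn-1-yl)-1,2-dioxan-3-yl]acetic acid (racemic)
Conditions: LiOH·H2O, THF/MeOH/H2O, 0 °C to rt; then 1 M HCl to pH 4, 0 °C
Reagents that add atoms: lithium hydroxide, [Li+].[OH-]
Why: Saponification and protodesilylation in one operation, since hydroxide should cleave both the methyl ester and the C(sp)–Si bond while the dialkyl peroxyketal is stable to base.

**Step 7**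
Reactants: 14 2-[(3S*,6R*)-6-methoxy-6-(pent-4-yn-1-yl)-1,2-dioxan-3-yl]acetic acid; 15 (4S)-4-benzyl-1,3-oxazolidin-2-one
Product: 17 (4S)-4-benzyl-3-{2-[(3S,6R)-6-methoxy-6-(pent-4-yn-1-yl)-1,2-dioxan-3-yl]acetyl}-1,3-oxazolidin-2-one, via mixed pivalic anhydride 16 (not isolated)
Conditions: PivCl, Et3N, THF, −20 °C; then 15, LiCl, −20 °C to rt; separation of the two diastereomers on silica gel
Reagents that add atoms: none
Why: N-acylation of the LiCl-activated oxazolidinone by the mixed anhydride converts the enantiomers into diastereomeric imides of different chromatographic mobility, so isolating the (3S,6R) imide sets the absolute configuration of both ring stereocentres by resolution.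

**Step 8**
Reactants: 18 dec-9-enal
Product: 19 (1E)-1-iodoundeca-1,10-diene
Conditions: CrCl2 (6 equiv), CHI3 (2 equiv), 1,4-dioxane/THF (6:1), 0 °C to rt
Reagents that add atoms: iodoform, IC(I)I
Why: Takai olefination, in which the geminal dichromium species from CHI3 adds to the aldehyde and eliminates to the E-vinyl iodide, the remote terminal alkene being inert.

**Step 9**
Reactants: 17 (4S)-4-benzyl-3-{2-[(3S,6R)-6-methoxy-6-(pent-4-yn-1-yl)-1,2-dioxan-3-yl]acetyl}-1,3-oxazolidin-2-one; 19 (1E)-1-iodoundeca-1,10-diene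
Product: 20 (4S)-4-benzyl-3-{2-[(3S,6R)-6-[(6E)-hexadeca-6,15-dien-4-yn-1-yl]-6-methoxy-1,2-dioxan-3-yl]acetyl}-1,3-oxazolidin-2-one
Conditions: Pd(PPh3)4 (5 mol %), CuI (10 mol %), Et3N, THF, rt, degassed, dark
Reagents that add atoms: none
Why: Sonogashira coupling with retention of the E geometry of the vinyl iodide; a dialkyl peroxyketal should tolerate zerovalent palladium, CuI and a tertiary amine at room temperature, and Et3N is too weak to trigger retro-oxa-Michael opening of the β-peroxy imide.

**Step 10**
Reactants: 20 (4S)-4-benzyl-3-{2-[(3S,6R)-6-[(6E)-hexadeca-6,15-dien-4-yn-1-yl]-6-methoxy-1,2-dioxan-3-yl]acetyl}-1,3-oxazolidin-2-one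
Product: 21 2-[(3S,6R)-6-[(6E)-hexadeca-6,15-dien-4-yn-1-yl]-6-methoxy-1,2-dioxan-3-yl]acetic acid (CNP0125368.1)
Conditions: LiOH·H2O, 30% H2O2, THF/H2O, 0 °C; then Na2SO3; 1 M HCl to pH 4, 0 °C
Reagents that add atoms: hydrogen peroxide, OO
Why: Evans auxiliary cleavage, in which LiOOH attacks the exocyclic imide carbonyl selectively at 0 °C and sulfite reduces the peracid, conditions that leave the peroxyketal, the enyne and the terminal alkene untouched and do not epimerise C3.

**Compound list**
1 | methyl 4-chloro-4-oxobutanoate | COC(=O)CCC(=O)Cl | starting material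
2 | dimethylamine | CNC | starting material
3 | methyl 4-(dimethylamino)-4-oxobutanoate | COC(=O)CCC(=O)N(C)C | intermediate
4 | ethylene | C=C | starting material
5 | (4-methoxy-4-oxobut-1-en-1-ylidene)dimethylammonium trifluoromethanesulfonate (keteniminium triflate) | COC(=O)CC=C=[N+](C)C.[O-]S(=O)(=O)C(F)(F)F | intermediate
6 | [2-(2-methoxy-2-oxoethyl)cyclobutylidene]dimethylammonium trifluoromethanesulfonate (cyclobutaniminium triflate, racemic) | COC(=O)CC1CCC1=[N+](C)C.[O-]S(=O)(=O)C(F)(F)F | intermediate
7 | methyl 2-(2-oxocyclobutyl)acetate (racemic) | COC(=O)CC1CCC1=O | intermediate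
8 | (5-chloropent-1-yn-1-yl)trimethylsilane | C[Si](C)(C)C#CCCCCl | starting material
9 | [5-(trimethylsilyl)pent-4-yn-1-yl]magnesium chloride (Grignard reagent) | C[Si](C)(C)C#CCCC[Mg]Cl | intermediate
10 | methyl 2-{2-hydroxy-2-[5-(trimethylsilyl)pent-4-yn-1-yl]cyclobutyl}acetate (racemic, hydroxyl cis to the ester arm) | C[Si](C)(C)C#CCCC[C@]1(O)CC[C@H]1CC(=O)OC | intermediate
11 | methyl 3-hydroperoxy-6-oxo-11-(trimethylsilyl)undec-10-ynoate (racemic) | COC(=O)CC(OO)CCC(=O)CCCC#C[Si](C)(C)C | intermediate
12 | methyl 2-{6-hydroxy-6-[5-(trimethylsilyl)pent-4-yn-1-yl]-1,2-dioxan-3-yl}acetate (racemic, both hemiketal epimers) | C[Si](C)(C)C#CCCCC1(O)CCC(CC(=O)OC)OO1 | intermediate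
13 | methyl 2-{(3S*,6R*)-6-methoxy-6-[5-(trimethylsilyl)pent-4-yn-1-yl]-1,2-dioxan-3-yl}acetate (racemic, OMe cis to the ester arm) | C[Si](C)(C)C#CCCC[C@]1(OC)CC[C@@H](CC(=O)OC)OO1 | intermediate
14 | 2-[(3S*,6R*)-6-methoxy-6-(pent-4-yn-1-yl)-1,2-dioxan-3-yl]acetic acid (racemic) | C#CCCC[C@]1(OC)CC[C@@H](CC(=O)O)OO1 | intermediate
15 | (4S)-4-benzyl-1,3-oxazolidin-2-one | O=C1OC[C@H](Cc2ccccc2)N1 | starting material
16 | 2-[(3S*,6R*)-6-methoxy-6-(pent-4-yn-1-yl)-1,2-dioxan-3-yl]acetic pivalic anhydride (racemic) | C#CCCC[C@]1(OC)CC[C@@H](CC(=O)OC(=O)C(C)(C)C)OO1 | intermediate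
17 | (4S)-4-benzyl-3-{2-[(3S,6R)-6-methoxy-6-(pent-4-yn-1-yl)-1,2-dioxan-3-yl]acetyl}-1,3-oxazolidin-2-one | C#CCCC[C@]1(OC)CC[C@@H](CC(=O)N2[C@@H](Cc3ccccc3)COC2=O)OO1 | intermediate
18 | dec-9-enal | C=CCCCCCCCC=O | starting material
19 | (1E)-1-iodoundeca-1,10-diene | C=CCCCCCCC/C=C/I | intermediate
20 | (4S)-4-benzyl-3-{2-[(3S,6R)-6-[(6E)-hexadeca-6,15-dien-4-yn-1-yl]-6-methoxy-1,2-dioxan-3-yl]acetyl}-1,3-oxazolidin-2-one | C=CCCCCCCC/C=C/C#CCCC[C@]1(OC)CC[C@@H](CC(=O)N2[C@@H](Cc3ccccc3)COC2=O)OO1 | intermediate
21 | 2-[(3S,6R)-6-[(6E)-hexadeca-6,15-dien-4-yn-1-yl]-6-methoxy-1,2-dioxan-3-yl]acetic acid | C=CCCCCCCC/C=C/C#CCCC[C@]1(OC)CC[C@@H](CC(=O)O)OO1 | target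

**Step count.** Total: 10 steps. Longest linear sequence: 9 steps (steps 1–7, 9, 10).

**Steps most likely to fail**

Step 2. The keteniminium ion may be consumed by attack of the neighbouring ester carbonyl oxygen on the iminium carbon (five-membered ring closure) or by self-condensation before the weakly nucleophilic ethylene intercepts it. The fallback carries no ester through the cycloaddition. It sets out from ethylene 4: N,N-dimethylacetamide under the same Tf2O/collidine/ethylene conditions, then aqueous hydrolysis, should give cyclobutanone F1. Condensation with 1,1-dimethylhydrazine gives cyclobutanone N,N-dimethylhydrazone F2. Deprotonation with LDA (THF, −78 °C) and alkylation with methyl bromoacetate gives methyl 2-[2-(2,2-dimethylhydrazinylidene)cyclobutyl]acetate F3. Two-phase hydrolysis with aqueous oxalic acid returns to the route at 7.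

Step 4. The peroxyl radical may lose oxygen to give the γ-hydroxy ketone or the 1,4-diketone, β-scission may be only partly regioselective, or the substrate may lactonise on the Lewis-acidic cobalt before the alkoxy radical forms. The fallback separates ring opening from peroxide formation. It sets out from 10: PhI(OAc)2/I2 under visible light (alkoxy radical fragmentation through the hypoiodite) should give methyl 3-iodo-6-oxo-11-(trimethylsilyl)undec-10-ynoate F4. DBU then eliminates to methyl (2E)-6-oxo-11-(trimethylsilyl)undec-2-en-10-ynoate F5. HC(OMe)3/MeOH/TsOH gives methyl (2E)-6,6-dimethoxy-11-(trimethylsilyl)undec-2-en-10-ynoate F6. Exchange with anhydrous ethereal H2O2 and catalytic acid gives methyl (2E)-6-hydroperoxy-6-methoxy-11-(trimethylsilyl)undec-2-en-10-ynoate F7. Et2NH in CF3CH2OH closes the ring by 6-exo conjugate addition of the hydroperoxide; brief MeOH/TsOH equilibration of the ketal centre brings the material back to the route at 13.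

Step 3. The tertiary alkoxide may lactonise onto the cis ester arm during addition or handling, leaving no free hydroxyl for step 4. The fallback accepts the lactone and moves the arm to the alcohol oxidation level. It sets out from 7 and 9: after the addition the mixture is warmed to complete lactonisation to cis-fused 1-[5-(trimethylsilyl)pent-4-yn-1-yl]-2-oxabicyclo[3.2.0]heptan-3-one F8. LiBH4 in THF reduces it to 2-(2-hydroxyethyl)-1-[5-(trimethylsilyl)pent-4-yn-1-yl]cyclobutan-1-ol F9. Co(acac)2/O2 as in step 4 gives 6-(2-hydroxyethyl)-3-[5-(trimethylsilyl)pent-4-yn-1-yl]-1,2-dioxan-3-ol F10. MeOH/TsOH gives 2-{(3S*,6R*)-6-methoxy-6-[5-(trimethylsilyl)pent-4-yn-1-yl]-1,2-dioxan-3-yl}ethan-1-ol F11. K2CO3/MeOH gives 2-[(3S*,6R*)-6-methoxy-6-(pent-4-yn-1-yl)-1,2-dioxan-3-yl]ethan-1-ol F12. Oxidation with TEMPO (cat.)/PhI(OAc)2 in MeCN/H2O returns to the route at 14.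

**Further compounds**
F1 | step 2 | cyclobutanone | O=C1CCC1
F2 | step 2 | cyclobutanone N,N-dimethylhydrazone | CN(C)N=C1CCC1
F3 | step 2 | methyl 2-[2-(2,2-dimethylhydrazinylidene)cyclobutyl]acetate (racemic) | COC(=O)CC1CCC1=NN(C)C
F4 | step 4 | methyl 3-iodo-6-oxo-11-(trimethylsilyl)undec-10-ynoate (racemic) | COC(=O)CC(I)CCC(=O)CCCC#C[Si](C)(C)C
F5 | step 4 | methyl (2E)-6-oxo-11-(trimethylsilyl)undec-2-en-10-ynoate | COC(=O)/C=C/CCC(=O)CCCC#C[Si](C)(C)C
F6 | step 4 | methyl (2E)-6,6-dimethoxy-11-(trimethylsilyl)undec-2-en-10-ynoate | COC(=O)/C=C/CCC(OC)(OC)CCCC#C[Si](C)(C)C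
F7 | step 4 | methyl (2E)-6-hydroperoxy-6-methoxy-11-(trimethylsilyl)undec-2-en-10-ynoate (racemic) | COC(=O)/C=C/CCC(OC)(OO)CCCC#C[Si](C)(C)C
F8 | step 3 | cis-fused 1-[5-(trimethylsilyl)pent-4-yn-1-yl]-2-oxabicyclo[3.2.0]heptan-3-one (racemic) | C[Si](C)(C)C#CCCC[C@]1(O2)CC[C@H]1CC2=O
F9 | step 3 | 2-(2-hydroxyethyl)-1-[5-(trimethylsilyl)pent-4-yn-1-yl]cyclobutan-1-ol (racemic, hydroxyl cis to the hydroxyethyl arm) | C[Si](C)(C)C#CCCC[C@]1(O)CC[C@H]1CCO
F10 | step 3 | 6-(2-hydroxyethyl)-3-[5-(trimethylsilyl)pent-4-yn-1-yl]-1,2-dioxan-3-ol (racemic, both hemiketal epimers) | C[Si](C)(C)C#CCCCC1(O)CCC(CCO)OO1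
F11 | step 3 | 2-{(3S*,6R*)-6-methoxy-6-[5-(trimethylsilyl)pent-4-yn-1-yl]-1,2-dioxan-3-yl}ethan-1-ol (racemic) | C[Si](C)(C)C#CCCC[C@]1(OC)CC[C@@H](CCO)OO1
F12 | step 3 | 2-[(3S*,6R*)-6-methoxy-6-(pent-4-yn-1-yl)-1,2-dioxan-3-yl]ethan-1-ol (racemic) | C#CCCC[C@]1(OC)CC[C@@H](CCO)OO1
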